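## Plan

1. Labels: ring A is the benzo ring (C3a, C4 to C7, C7a), ring B the dihydrofuran (O1, C2, C3), ring C the 3,4,5-trimethoxyphenyl group. The retrosynthesis first cuts C5–allyl, leading back to a C5 aryl triflate and hence a C5 phenol. It then cuts O1–C2 and C3a–C3 together, which leaves 2-(benzyloxy)-1,4-benzoquinone and (E)-isoelemicin.
2. Enabling feature: O1–C7a–C3a is a three-atom unit of ring A, and C3a lies beta to C5. With C5 and C7a raised to carbonyls (quinone level), C3a becomes a Michael acceptor carbon and O1 a carbonyl oxygen. C2 is benzylic to ring C and can carry the cation that links the two bond formations.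
3. Forward order: a Suzuki–Miyaura coupling gives the E alkene and a Teuber oxidation gives the quinone. A chiral titanium TADDOLate (3+2) cycloaddition then closes ring B and re-aromatises ring A.
4. The helpers are removed afterwards. The C5 oxygen becomes a triflate, the O6 benzyl group is hydrogenolysed, and the triflate is exchanged for allyl.
5. Stereochemistry: the trans C2/C3 relationship comes from the E alkene and the mode of ring closure. The absolute configuration comes from the TADDOL ligand. No later step touches C2 or C3.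

Key step: step 3

Assumption: the titanium complex of (4R,5R)-TADDOL ((4R,5R)-2,2-dimethyl-α,α,α′,α′-tetraphenyl-1,3-dioxolane-4,5-dimethanol) is taken to lead to the (2S,3S) series. If the sense of induction is the opposite one, the equally available (4S,5S)-diol is used and nothing else changes.

## Route

Step 1
Reactants: 1 5-bromo-1,2,3-trimethoxybenzene; 2 (E)-prop-1-enylboronic acid pinacol ester
Product: 3 (E)-isoelemicin, 1,2,3-trimethoxy-5-[(E)-prop-1-enyl]benzene
Conditions: Pd(dppf)Cl2 (cat.), K2CO3, dioxane/H2O, 80 °C
Reagents that add atoms: none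
Why: The Suzuki–Miyaura coupling of an aryl bromide with an alkenylboronate keeps the alkene geometry, so it should give the pure E alkene on which the trans relationship of the target depends.

Step 2
Reactants: 4 2-(benzyloxy)phenol
Product: 5 2-(benzyloxy)-1,4-benzoquinone
Conditions: K2[ON(SO3)2] (2.2 equiv), KH2PO4 buffer, H2O/acetone, 0 °C to rt
Reagents that add atoms: potassium nitrosodisulfonate, [K+].[K+].[O]N(S(=O)(=O)[O-])S(=O)(=O)[O-]
Why: In the Teuber oxidation one nitrosodisulfonate radical removes the phenolic hydrogen and a second one delivers oxygen to the free para position, which should give the p-quinone and leave the benzyl ether untouched.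

Step 3
Reactants: 5 2-(benzyloxy)-1,4-benzoquinone; 3 (E)-isoelemicin
Product: 6 (2S,3S)-6-(benzyloxy)-3-methyl-2-(3,4,5-trimethoxyphenyl)-2,3-dihydro-1-benzofuran-5-ol (trans)
Conditions: TiCl4 + Ti(OiPr)4 (1:1) and (4R,5R)-TADDOL (2 equiv of the resulting TiCl2(TADDOLate)), 4 Å MS, CH2Cl2, rt; then 5, −78 °C; then 3, −78 to −20 °C; sat. aq NaHCO3
Reagents that add atoms: none
Why: The tetravalent titanium centre chelates the C1 carbonyl oxygen and the neighbouring benzyloxy oxygen of 5, which makes quinone C5 (the later C3a) the most electrophilic carbon, so the methyl-bearing alkene carbon of 3 attacks there (bond C3a–C3) and leaves a cation at the carbon benzylic to ring C. The C4 carbonyl oxygen next to the new bond (the later O1) captures this cation (bond O1–C2), and loss of the C3a proton re-aromatises ring A, which makes the sequence irreversible and drains the competing (2+2) cyclobutane and (5+2) bicyclo[3.2.1]octane closures of the same cation. The closest known reaction type is the titanium-promoted formal (3+2) cycloaddition of 2-alkoxy-1,4-benzoquinones with (E)-propenylarenes, including its TADDOLate variant. The only ring that closes is ring B, by a 5-exo-trig attack of oxygen on the quinone-methide-like form of the benzylic cation. C3 is set in the C–C bond formation, where the aryl groups of the C2-symmetric TADDOLate leave one face of the stacked alkene open to the bound quinone, and C2 follows from C3 because the cation closes with ring C and the methyl group on opposite faces of ring B, as both the E geometry and the thermodynamic preference demand. The step needs regioselectivity on the quinone (C5 over C6, secured by the chelate), regioselectivity on the alkene (secured by the benzylic cation) and O- over C-closure (secured by the C3a–H that allows aromatisation).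

Step 4
Reactants: 6 (2S,3S)-6-(benzyloxy)-3-methyl-2-(3,4,5-trimethoxyphenyl)-2,3-dihydro-1-benzofuran-5-ol
Product: 7 (2S,3S)-6-(benzyloxy)-3-methyl-2-(3,4,5-trimethoxyphenyl)-2,3-dihydro-1-benzofuran-5-yl trifluoromethanesulfonate
Conditions: PhNTf2, Et3N, DMAP (cat.), CH2Cl2, 0 °C to rt
Reagents that add atoms: N-phenylbis(trifluoromethanesulfonimide), O=S(=O)(N(c1ccccc1)S(=O)(=O)C(F)(F)F)C(F)(F)F
Why: Sulfonylation of the only free phenol with a mild triflyl donor turns the helper oxygen at C5 into a leaving group for cross-coupling, without acid that could ionise the C2–O1 bond.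

Step 5
Reactants: 7 (2S,3S)-6-(benzyloxy)-3-methyl-2-(3,4,5-trimethoxyphenyl)-2,3-dihydro-1-benzofuran-5-yl trifluoromethanesulfonate
Product: 8 (2S,3S)-6-hydroxy-3-methyl-2-(3,4,5-trimethoxyphenyl)-2,3-dihydro-1-benzofuran-5-yl trifluoromethanesulfonate
Conditions: H2 (1 atm), Pd/C, EtOAc, rt, no base
Reagents that add atoms: none
Why: Hydrogenolysis of the primary aryl benzyl ether should be faster than cleavage of the hindered secondary cyclic C2–O1 bond, aryl triflates are inert without added base, and the step is placed before the reducible allyl group exists.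

Step 6
Reactants: 8 (2S,3S)-6-hydroxy-3-methyl-2-(3,4,5-trimethoxyphenyl)-2,3-dihydro-1-benzofuran-5-yl trifluoromethanesulfonate; 9 allyltributylstannane
Product: 10 (2S,3S)-5-allyl-3-methyl-2-(3,4,5-trimethoxyphenyl)-2,3-dihydro-1-benzofuran-6-ol (target)
Conditions: Pd(PPh3)4 (cat.), LiCl, DMF, 90 °C
Reagents that add atoms: none
Why: In the Stille coupling zerovalent palladium inserts into the C5–OTf bond, LiCl assists transmetalation from the allylstannane, and the neutral medium tolerates the free phenol and leaves C2 and C3 untouched.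

## Compound list

1 | 5-bromo-1,2,3-trimethoxybenzene | COc1cc(Br)cc(OC)c1OC | starting material
2 | (E)-prop-1-enylboronic acid pinacol ester | C/C=C/B1OC(C)(C)C(C)(C)O1 | starting material
3 | (E)-isoelemicin | C/C=C/c1cc(OC)c(OC)c(OC)c1 | intermediate
4 | 2-(benzyloxy)phenol | Oc1ccccc1OCc1ccccc1 | starting material
5 | 2-(benzyloxy)-1,4-benzoquinone | O=C1C=CC(=O)C(OCc2ccccc2)=C1 | intermediate
6 | (2S,3S)-6-(benzyloxy)-3-methyl-2-(3,4,5-trimethoxyphenyl)-2,3-dihydro-1-benzofuran-5-ol | Oc1cc2c(cc1OCc1ccccc1)O[C@H](c1cc(OC)c(OC)c(OC)c1)[C@H]2C | intermediate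
7 | (2S,3S)-6-(benzyloxy)-3-methyl-2-(3,4,5-trimethoxyphenyl)-2,3-dihydro-1-benzofuran-5-yl trifluoromethanesulfonate | O=S(=O)(Oc1cc2c(cc1OCc1ccccc1)O[C@H](c1cc(OC)c(OC)c(OC)c1)[C@H]2C)C(F)(F)F | intermediate
8 | (2S,3S)-6-hydroxy-3-methyl-2-(3,4,5-trimethoxyphenyl)-2,3-dihydro-1-benzofuran-5-yl trifluoromethanesulfonate | O=S(=O)(Oc1cc2c(cc1O)O[C@H](c1cc(OC)c(OC)c(OC)c1)[C@H]2C)C(F)(F)F | intermediate
9 | allyltributylstannane | C=CC[Sn](CCCC)(CCCC)CCCC | starting material
10 | (2S,3S)-5-allyl-3-methyl-2-(3,4,5-trimethoxyphenyl)-2,3-dihydro-1-benzofuran-6-ol | C=CCc1cc2c(cc1O)O[C@H](c1cc(OC)c(OC)c(OC)c1)[C@H]2C | target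

Total step count: 6. Longest linear sequence: 5 (step 1 or step 2, then steps 3, 4, 5 and 6).

## Steps most likely to fail

**Step 3.** The chiral titanium complex may discriminate poorly between the alkene faces with the larger benzyloxy group. The benzylic cation may also leak into the four-membered or bicyclic closures.
- The fallback sets out from 3 and 5 and comes back at 6.
- The cycloaddition is run with the achiral promoter TiCl4/Ti(OiPr)4 in CH2Cl2 from −78 to 0 °C. This should give racemic trans-6-(benzyloxy)-3-methyl-2-(3,4,5-trimethoxyphenyl)-2,3-dihydro-1-benzofuran-5-ol F1.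
- The free C5 phenol is acylated with (1S)-camphanic chloride (Et3N, DMAP, CH2Cl2). This gives the (2S,3S)-dihydrobenzofuranyl (1S,4R)-camphanate F2 and the (2R,3R)-dihydrobenzofuranyl (1S,4R)-camphanate F3.
- The two esters are separated by crystallisation or chromatography. LiOH in THF/H2O then cleaves F2 to 6.
- The absolute configuration then comes from a classical resolution instead of from asymmetric induction.

**Step 6.** Oxidative addition into the electron-rich triflate may be slow. The allyl double bond may migrate into conjugation, or the triflyl group may move between the neighbouring oxygens.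
- The fallback sets out from 8 and comes back at 10. It replaces the cross-coupling by a sigmatropic C–C bond formation.
- The triflate is reduced (H2, Pd/C, Et3N, MeOH) to (2S,3S)-3-methyl-2-(3,4,5-trimethoxyphenyl)-2,3-dihydro-1-benzofuran-6-ol F4.
- Allyl bromide and K2CO3 in acetone give (2S,3S)-6-(allyloxy)-3-methyl-2-(3,4,5-trimethoxyphenyl)-2,3-dihydro-1-benzofuran F5.
- An aromatic Claisen rearrangement (N,N-diethylaniline, 190 °C) should move the allyl group to C5 and give 10.
- C7 lies between two oxygen-bearing carbons and next to the ring fusion, so it is the more hindered ortho position.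

**Step 5.** Over-reduction may occur, by cleavage of the benzylic C2–O1 bond or by loss of the triflate.
- The fallback sets out from 7 and comes back at 10. It inverts the order of events so that no hydrogenation is needed.
- Stille coupling of 7 with 9 (Pd(PPh3)4, LiCl, DMF, 90 °C) gives (2S,3S)-5-allyl-6-(benzyloxy)-3-methyl-2-(3,4,5-trimethoxyphenyl)-2,3-dihydro-1-benzofuran F6.
- The benzyl group is then transferred to a cation scavenger with BCl3 and pentamethylbenzene in CH2Cl2 at −78 °C. These conditions spare the allyl group and the methyl ethers.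

## Further compounds

F1 | step 3 | racemic trans-6-(benzyloxy)-3-methyl-2-(3,4,5-trimethoxyphenyl)-2,3-dihydro-1-benzofuran-5-ol (both enantiomers) | Oc1cc2c(cc1OCc1ccccc1)O[C@H](c1cc(OC)c(OC)c(OC)c1)[C@H]2C.Oc1cc2c(cc1OCc1ccccc1)O[C@@H](c1cc(OC)c(OC)c(OC)c1)[C@@H]2C
F2 | step 3 | (2S,3S)-6-(benzyloxy)-3-methyl-2-(3,4,5-trimethoxyphenyl)-2,3-dihydro-1-benzofuran-5-yl (1S,4R)-camphanate | O=C(Oc1cc2c(cc1OCc1ccccc1)O[C@H](c1cc(OC)c(OC)c(OC)c1)[C@H]2C)[C@@]45CC[C@@](C)(C(=O)O4)C5(C)C
F3 | step 3 | (2R,3R)-6-(benzyloxy)-3-methyl-2-(3,4,5-trimethoxyphenyl)-2,3-dihydro-1-benzofuran-5-yl (1S,4R)-camphanate | O=C(Oc1cc2c(cc1OCc1ccccc1)O[C@@H](c1cc(OC)c(OC)c(OC)c1)[C@@H]2C)[C@@]45CC[C@@](C)(C(=O)O4)C5(C)C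
F4 | step 6 | (2S,3S)-3-methyl-2-(3,4,5-trimethoxyphenyl)-2,3-dihydro-1-benzofuran-6-ol | Oc1ccc2c(c1)O[C@H](c1cc(OC)c(OC)c(OC)c1)[C@H]2C
F5 | step 6 | (2S,3S)-6-(allyloxy)-3-methyl-2-(3,4,5-trimethoxyphenyl)-2,3-dihydro-1-benzofuran | C=CCOc1ccc2c(c1)O[C@H](c1cc(OC)c(OC)c(OC)c1)[C@H]2C
F6 | step 5 | (2S,3S)-5-allyl-6-(benzyloxy)-3-methyl-2-(3,4,5-trimethoxyphenyl)-2,3-dihydro-1-benzofuran | C=CCc1cc2c(cc1OCc1ccccc1)O[C@H](c1cc(OC)c(OC)c(OC)c1)[C@H]2C
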